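1 is the value to hold each tank against. Take the tank number: the first-order drain constant of D times the mean residence time, a Damköhler number. If a stirred tank at steady state loses D at that constant, its outlet D is the formed share (the part of the charge that has become D) divided by one plus the tank number. In logarithms, an error in the formed share reaches the outlet D at full weight, and an error in the constant arrives weighted by the tank number over one plus itself.

| flask | G | remark | time |
|---|---|---|---|
| elm | 34 mM | run made earlier |  |
| ash | 68 mM | run made earlier |  |
| Tuesday's | 34 mM | plug flow through a tube for 25 h, no back-mixing | 25 h |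
| Thursday's | 34 mM | a single well-mixed tank run continuously and read at steady state, 250 h in it on average |  |
| Wednesday's | 34 mM | one stirred flow tank at steady state, fed with the mixture as stated, mean residence time 25 h |  |
| Friday's | 34 mM | a closed flask charged with all of it at once and left for 25 h | 25 h |

elm run (percent of the G charged)

| time / h | D / % | G / % |
|---|---|---|
| 2.00 | 62.9 | 25.4 |
| 6.00 | 54.3 | 20.4 |
| 12.0 | 40.6 | 16.6 |
| 20.0 | 31.3 | 12.5 |
| 25.0 | 26.0 | 10.3 |

ash run (percent of the G charged)

| time / h | D / % | G / % |
|---|---|---|
| 0.200 | 41.5 | 55.0 |
| 0.667 | 57.7 | 34.8 |
| 1.33 | 52.3 | 35.0 |
| 2.00 | 50.6 | 29.0 |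
| 2.50 | 49.3 | 31.0 |

- the set-up with the highest amount of D at the outlet or at the end, in percent of the G put in ("none" if the first two lie within 2 percentage points) (Tuesday's / Thursday's / Wednesday's / Friday's / none)
- amount of D at the outlet or at the end, in percent of the G put in, Tuesday's
- amount of D at the outlet or at the end, in percent of the G put in, Thursday's
- amount of D at the outlet or at the end, in percent of the G put in, Wednesday's
- amount of D at the outlet or at the end, in percent of the G put in, Friday's

- the stated concentrations are those of everything mixed, before any reaction; amounts are the same in each set-up
- the earlier runs were made in a closed, stirred flask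

Which numbers must be good? Tuesday's tube and Friday's closed flask repeat the elm charge for 25 h, so the elm reading at that time serves as their answer, and its scatter of 1 percentage point passes straight through. The tanks are different: the constant's weight, reckoned from the two elm readings at 2.00 h and 25.0 h, is 0.490 in Wednesday's tank and 0.906 in Thursday's, which is more, so Thursday's needs it better.

The number itself comes from the elm run, where D falls from 62.9% at 2.00 h to 26.0% at 25.0 h, which reads as 0.0384 h⁻¹. The tank number, that constant times the mean residence time, is 0.960 for Wednesday's and 9.60 for Thursday's, ten times as large. Wednesday's beats the elm reading if its formed share exceeds 51.0%, and the elm run held 62.9% as D at 2.00 h, which is more. My own span, from that reading up to the whole charge, is 32.1% to 51.0% for Wednesday's and 5.93% to 9.43% for Thursday's.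

The forecast names Wednesday's, with 38% (33% to 42%) there, 8.2% (5.5% to 11%) for Thursday's, and 26% and 26% for Tuesday's and Friday's, each 24.5% to 27.5%. For the drain it says “Roughly D→waste at 0.04 /h”.

The flask gives 34.8% for Wednesday's, higher than the others, against 25.1% for Tuesday's, 25.1% for Friday's and 7.48% for Thursday's.

    G ⇌ D + J (K = 0.0590 M, k = 9.00 × 10⁻⁴ s⁻¹)
    D → Z (k = 1.20 × 10⁻⁵ s⁻¹)
    2 G → L (k = 8.30 × 10⁻⁴ M⁻¹ s⁻¹)

Wednesday's tank stood at [G] = 5.25 mM, with 15.4% of the charge as G at the outlet. With the D → Z constant above, its tank number is 1.08, where the elm reading gave 0.960, and this turns the outlet D into a formed share of 72.5%, which is 21 points above the 51.0% reckoned as the hurdle. Thursday's tank, with a tank number of 10.8 on the same constant, comes to a formed share of 88.3%.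

(The runs are simulated with constants of no real substance, noise included.)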